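The runs were computed with constants of no real substance, noise included.

One unit carries this flask: electrophile consumed per nucleophile charged, the uptake. Its zero is the symmetric case, one electrophile per nucleophile. The flask is charged at 1.25, so a strict one-to-one count leaves 20.0% of its electrophile unreacted.

the same everywhere: free base 2.16 M

| charge | electrophile | nucleophile | remark | time |
|---|---|---|---|---|
| beta | 0.48 M | 0.576 M | run made earlier |  |
| alpha | 1.1 M | 0.576 M | run made earlier |  |
| delta | 0.72 M | 0.86 M | run made earlier |  |
| flask | 0.72 M | 0.576 M |  | 15 min |

| run | time / min | electrophile / % | target / % |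
|---|---|---|---|
| beta | 5.00 | 5.4 | 20.9 |
| beta | 10.0 | 0 | 19.7 |
| beta | 15.0 | 0 | 19.6 |
| beta | 20.0 | 1.3 | 20.4 |
| alpha | 1.33 | 49.3 | 6.7 |
| alpha | 3.00 | 26.2 | 4.6 |
| alpha | 8.00 | 9.0 | 1.3 |
| alpha | 20.0 | 4.2 | 0 |
| delta | 1.33 | 33.5 | 21.8 |
| delta | 3.00 | 8.6 | 20.5 |
| delta | 8.00 | 0 | 19.5 |
| delta | 20.0 | 0.4 | 18.9 |

(standard deviation of a reading: 1 percentage point)

- a reading or a percentage of target counts all its forms, free or not
- the earlier runs do not show how much of nucleophile is bound; that part of a forecast is a guess

1. part of the electrophile that has reacted at 15 min
2. share of free nucleophile in free nucleophile and protonated nucleophile together, at 15 min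

We turn the settings in turn. Electrophile first: by hand, more of it strains the uptake. Yet the alpha run, at 1.91 per nucleophile, reads 4.2% left at 20.0 min, which gives an uptake of 1.83, twice the symmetric count. That is a reading with its scatter, and the electrophile was still falling between the last two readings of the alpha run. Nucleophile next: by hand, more of it raises our reckoned ceiling, uptake times nucleophile over electrophile, which for this flask is 146% of the charge. The delta run, with more nucleophile, reads 0% at 8.00 min. Time: by hand it should matter little, and the beta run, at a lighter 0.833 per nucleophile, reads 0% at 10.0 min, while this flask has 15 min. Free base can't be read, since the runs hold it at one charge, so the free share stays a guess. Our reckoned ceiling says that the electrophile of this flask can go.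

The forecast says 99% (96% to 100%) reacted, as the flask's charge “lies well inside that capacity”, and, as a guess, 80% (50% to 97%) free.

The flask gives 99.9% reacted and 91.6% free, 12 percentage points above the forecast but inside its range.

    electrophile + nucleophile → acid set free + target (k = 0.0190 L mol⁻¹ s⁻¹)
    nucleophile + acid set free ⇌ protonated nucleophile, settled at all times (K = 170 L mol⁻¹)
    acid set free + free base ⇌ salt of the base (K = 390 L mol⁻¹, k = 0.640 L mol⁻¹ s⁻¹)
    electrophile + target → side product (k = 0.0960 L mol⁻¹ s⁻¹)
    nucleophile + target ⇌ idle adduct, settled at all times (K = 3.60 L mol⁻¹)

At 15.0 min the flask's side product, two electrophile each, carries 91.5% of the charge and target 8.31%, with 26.3% of the nucleophile still free, and the flask's uptake of 1.25 stands below the 1.83 read from the alpha run. For the neighbour flask with 0.14 M of nucleophile, that reading reckons 35.6% reacted. That neighbour gives 38.9%, an uptake of 2.00, with nucleophile, its limiting reagent, down to 0.0454% of its charge.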